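**Retrosynthetic overview**

1. Target 21 ⇐ lactonisation of syn-3,5-dihydroxy ester 20 ⇐ 1,3-syn reduction of δ-hydroxy-β-keto ester 18 ⇐ vinylogous aldol of enal 15 with Chan's diene 16.
2. Enal 15 ⇐ terminal alkyne 12 by hydrozirconation and CO insertion. An alkyne is carried rather than an alkene because a terminal alkene 1,7 to the styrene would ring-close under metathesis.
3. Alkyne 12 ⇐ anti diol 11 ⇐ β-hydroxy enone 10 (1,3-anti reduction, then double O-methylation).
4. Key disconnection: 10 ⇐ dithiane 9 ⇐ lithiated cinnamaldehyde dithiane (the aldehyde carbon as nucleophile) + (S)-epichlorohydrin 4 + acetylide 5, joined in one flask; 4 supplies the first stereocentre.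
5. Rings: the 1,3-dithiane is made first and removed in step 3; the δ-lactone, the only ring of the target, is closed last.

Assumption: lithium acetylide–ethylenediamine complex and Chan's diene (1-methoxy-1,3-bis(trimethylsilyloxy)buta-1,3-diene) are bought as such.

**Route**

Step 1
Reactants: 1 (E)-cinnamaldehyde; 2 propane-1,3-dithiol
Product: 3 2-[(E)-2-phenylethenyl]-1,3-dithiane
Conditions: BF3·OEt2 (cat.), CH2Cl2, −20 → 0 °C
Reagents that add atoms: none
Why: Lewis-acid thioacetalisation (Corey–Seebach dithiane formation) occurs at the carbonyl faster than thiol conjugate addition at low temperature and turns the aldehyde carbon into a latent acyl anion.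

Step 2
Reactants: 3 2-[(E)-2-phenylethenyl]-1,3-dithiane; 4 (S)-epichlorohydrin; 5 lithium acetylide–ethylenediamine complex
Product: 9 (2R)-1-{2-[(E)-2-phenylethenyl]-1,3-dithian-2-yl}pent-4-yn-2-ol, via lithiated dithiane 6 (not isolated), via lithium chlorohydrin alkoxide 7 (not isolated), via dithianyl epoxide 8 (not isolated)
Conditions: n-BuLi, THF, −78 °C; 4, −78 °C → rt; then 5, DMSO, 0 °C → rt; then H2O
Reagents that add atoms: none
Why: Corey–Seebach acyl-anion alkylation run as a one-flask three-component linchpin coupling, in which the allyl-type dithiane anion attacks the epoxide CH2 of 4 through its dithiane carbon (styrene conjugation is kept), the chlorohydrin alkoxide closes to terminal epoxide 8, and the acetylide opens 8 at its CH2; no bond to the carbinol carbon is broken, so C-2 of 9 carries the configuration of 4.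

Step 3
Reactants: 9 (2R)-1-{2-[(E)-2-phenylethenyl]-1,3-dithian-2-yl}pent-4-yn-2-ol
Product: 10 (1E,5R)-5-hydroxy-1-phenyloct-1-en-7-yn-3-one
Conditions: PhI(OCOCF3)2, NaHCO3, MeCN/H2O 9:1, 0 °C
Reagents that add atoms: water, O
Why: Stork–Zhao oxidative dithiane hydrolysis, in which sulfur is oxidised much faster than the styrene or the alkyne, water supplies the ketone oxygen, and the bicarbonate buffer keeps the β-hydroxy enone from dehydrating or closing by oxa-Michael addition.

Step 4
Reactants: 10 (1E,5R)-5-hydroxy-1-phenyloct-1-en-7-yn-3-one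
Product: 11 (1E,3S,5R)-1-phenyloct-1-en-7-yne-3,5-diol
Conditions: Me4NBH(OAc)3, MeCN/AcOH 1:1, −30 °C
Reagents that add atoms: none
Why: Evans–Saksena reduction, in which the free hydroxyl binds boron and hydride is delivered intramolecularly through a chair transition state (1,2-reduction of the enone), giving the 1,3-anti diol and so the (3S) carbinol from the (5R) one.

Step 5
Reactants: 11 (1E,3S,5R)-1-phenyloct-1-en-7-yne-3,5-diol
Product: 12 (1E,3S,5R)-3,5-dimethoxy-1-phenyloct-1-en-7-yne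
Conditions: Me3OBF4, 1,8-bis(dimethylamino)naphthalene, 4 Å MS, CH2Cl2, 0 °C → rt
Reagents that add atoms: trimethyloxonium tetrafluoroborate, C[O+](C)C.F[B-](F)(F)F
Why: Meerwein-salt O-methylation under buffered, non-basic conditions etherifies both secondary hydroxyls without deprotonating the terminal alkyne or ionising the cinnamyl-type alcohol, and no stereocentre is touched.

Step 6
Reactants: 12 (1E,3S,5R)-3,5-dimethoxy-1-phenyloct-1-en-7-yne
Product: 15 (2E,5R,7S,8E)-5,7-dimethoxy-9-phenylnona-2,8-dienal, via alkenylzirconocene chloride 13 (not isolated), via acylzirconocene chloride 14 (not isolated)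
Conditions: Cp2Zr(H)Cl, THF, rt; CO (1 atm), rt; then 1 M aq. HCl, 0 °C
Reagents that add atoms: carbon monoxide, [C-]#[O+]
Why: Schwartz hydrozirconation adds Zr–H syn and anti-Markovnikov to the terminal alkyne only (the internal styrene is far slower), CO inserts into the alkenyl–Zr bond with retention of E geometry, and protonolysis of the acylzirconocene releases the (E)-enal (Bertelo–Schwartz carbonylation).

Step 7
Reactants: 15 (2E,5R,7S,8E)-5,7-dimethoxy-9-phenylnona-2,8-dienal; 16 Chan's diene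
Product: 18 methyl (5R,6E,9R,11S,12E)-5-hydroxy-9,11-dimethoxy-3-oxo-13-phenyltrideca-6,12-dienoate, via bis-silyl aldol adduct 17 (not isolated)
Conditions: Ti(OiPr)4/(R)-BINOL (1:1, 10 mol %), 4 Å MS, THF, −78 °C → rt; then TFA, −78 °C → rt
Reagents that add atoms: none
Why: Catalytic enantioselective vinylogous Mukaiyama aldol in which Chan's diene reacts at its terminal carbon and the (R)-BINOL–titanium complex is expected, by analogy with its (R)-selective additions to benzaldehyde and cinnamaldehyde, to direct attack to the Re face of the enal and set the (5R) carbinol under catalyst control (this facial sense is recalled, not checked; use (S)-BINOL if it proves opposite).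

Step 8
Reactants: 18 methyl (5R,6E,9R,11S,12E)-5-hydroxy-9,11-dimethoxy-3-oxo-13-phenyltrideca-6,12-dienoate
Product: 20 methyl (3S,5R,6E,9R,11S,12E)-3,5-dihydroxy-9,11-dimethoxy-13-phenyltrideca-6,12-dienoate, via diethylboron chelate 19 (not isolated)
Conditions: Et2BOMe, THF/MeOH 4:1, −78 °C; NaBH4; then AcOH, MeOH co-evaporation
Reagents that add atoms: none
Why: Narasaka–Prasad reduction, in which Et2BOMe locks the β-hydroxy ketone as a six-membered boron chelate and external hydride adds axially to give the 1,3-syn diol, setting the (3S) centre from the (5R) one.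

Step 9
Reactants: 20 methyl (3S,5R,6E,9R,11S,12E)-3,5-dihydroxy-9,11-dimethoxy-13-phenyltrideca-6,12-dienoate
Product: 21 (4S,6R)-6-[(1E,4R,6S,7E)-4,6-dimethoxy-8-phenylocta-1,7-dien-1-yl]-4-hydroxyoxan-2-one
Conditions: PPTS (cat.), toluene, 60 °C
Reagents that add atoms: none
Why: Acid-catalysed lactonisation (intramolecular transesterification) of the syn-3,5-dihydroxy ester closes the six-membered ring through the C-5 hydroxyl under conditions too mild to ionise the allylic ethers or dehydrate the β-hydroxy lactone, and no stereocentre is touched.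

**Compound list**

1 | (E)-cinnamaldehyde | O=C/C=C/c1ccccc1 | starting material
2 | propane-1,3-dithiol | SCCCS | starting material
3 | 2-[(E)-2-phenylethenyl]-1,3-dithiane | c1ccccc1/C=C/C1SCCCS1 | intermediate
4 | (S)-epichlorohydrin, (2S)-2-(chloromethyl)oxirane | ClC[C@@H]1CO1 | starting material
5 | lithium acetylide–ethylenediamine complex, LiC≡CH·H2NCH2CH2NH2 | [Li+].[C-]#C.NCCN | starting material
6 | 2-lithio-2-[(E)-2-phenylethenyl]-1,3-dithiane | [Li]C1(/C=C/c2ccccc2)SCCCS1 | intermediate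
7 | lithium (2S)-1-chloro-3-{2-[(E)-2-phenylethenyl]-1,3-dithian-2-yl}propan-2-olate | [Li+].[O-][C@H](CCl)CC1(/C=C/c2ccccc2)SCCCS1 | intermediate
8 | 2-{[(2S)-oxiran-2-yl]methyl}-2-[(E)-2-phenylethenyl]-1,3-dithiane | O1C[C@@H]1CC2(/C=C/c3ccccc3)SCCCS2 | intermediate
9 | (2R)-1-{2-[(E)-2-phenylethenyl]-1,3-dithian-2-yl}pent-4-yn-2-ol | O[C@H](CC#C)CC1(/C=C/c2ccccc2)SCCCS1 | intermediate
10 | (1E,5R)-5-hydroxy-1-phenyloct-1-en-7-yn-3-one | O[C@H](CC#C)CC(=O)/C=C/c1ccccc1 | intermediate
11 | (1E,3S,5R)-1-phenyloct-1-en-7-yne-3,5-diol | O[C@H](CC#C)C[C@@H](/C=C/c1ccccc1)O | intermediate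
12 | (1E,3S,5R)-3,5-dimethoxy-1-phenyloct-1-en-7-yne | CO[C@H](CC#C)C[C@@H](/C=C/c1ccccc1)OC | intermediate
13 | chlorobis(cyclopentadienyl)[(1E,4R,6S,7E)-4,6-dimethoxy-8-phenylocta-1,7-dien-1-yl]zirconium, Cp2Zr(Cl)(alkenyl) | CO[C@H](C/C=C/[Zr](Cl)(C1C=CC=C1)C1C=CC=C1)C[C@@H](/C=C/c1ccccc1)OC | intermediate
14 | chlorobis(cyclopentadienyl)[(2E,5R,7S,8E)-5,7-dimethoxy-9-phenylnona-2,8-dienoyl]zirconium, Cp2Zr(Cl)(acyl) | CO[C@H](C/C=C/C(=O)[Zr](Cl)(C1C=CC=C1)C1C=CC=C1)C[C@@H](/C=C/c1ccccc1)OC | intermediate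
15 | (2E,5R,7S,8E)-5,7-dimethoxy-9-phenylnona-2,8-dienal | CO[C@H](C/C=C/C=O)C[C@@H](/C=C/c1ccccc1)OC | intermediate
16 | Chan's diene, 1-methoxy-1,3-bis(trimethylsilyloxy)buta-1,3-diene | COC(O[Si](C)(C)C)=CC(=C)O[Si](C)(C)C | starting material
17 | methyl (5R,6E,9R,11S,12E)-9,11-dimethoxy-13-phenyl-3,5-bis(trimethylsilyloxy)trideca-2,6,12-trienoate | CO[C@H](C/C=C/[C@H](O[Si](C)(C)C)CC(O[Si](C)(C)C)=CC(=O)OC)C[C@@H](/C=C/c1ccccc1)OC | intermediate
18 | methyl (5R,6E,9R,11S,12E)-5-hydroxy-9,11-dimethoxy-3-oxo-13-phenyltrideca-6,12-dienoate | CO[C@H](C/C=C/[C@H](O)CC(=O)CC(=O)OC)C[C@@H](/C=C/c1ccccc1)OC | intermediate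
19 | methyl (5R,6E,9R,11S,12E)-5-(diethylboranyloxy)-9,11-dimethoxy-3-oxo-13-phenyltrideca-6,12-dienoate (boron chelated to the ketone) | CO[C@H](C/C=C/[C@H](OB(CC)CC)CC(=O)CC(=O)OC)C[C@@H](/C=C/c1ccccc1)OC | intermediate
20 | methyl (3S,5R,6E,9R,11S,12E)-3,5-dihydroxy-9,11-dimethoxy-13-phenyltrideca-6,12-dienoate | CO[C@H](C/C=C/[C@H](O)C[C@H](O)CC(=O)OC)C[C@@H](/C=C/c1ccccc1)OC | intermediate
21 | (4S,6R)-6-[(1E,4R,6S,7E)-4,6-dimethoxy-8-phenylocta-1,7-dien-1-yl]-4-hydroxyoxan-2-one | CO[C@H](C/C=C/[C@H]1C[C@H](O)CC(=O)O1)C[C@@H](/C=C/c1ccccc1)OC | target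

**Step count and risks**

Total steps: 9. Longest linear sequence: 9 (fully linear from cinnamaldehyde).

Steps most likely to fail:

Step 2. The dithiane anion is ambident (attack through the benzylic carbon would give a ketene dithioacetal). Direct chloride displacement on 4 would erode the enantiomeric purity. The acetylide stage must also tolerate the salts of the first stage. Fallback, setting out from 4 and 5: the non-ambident formyl-anion equivalent 1,3-dithiane F1 is lithiated (n-BuLi) and added to 4 to give 2-{[(2S)-oxiran-2-yl]methyl}-1,3-dithiane F2. Reagent 5 in DMSO opens it to (2R)-1-(1,3-dithian-2-yl)pent-4-yn-2-ol F3. PhI(OCOCF3)2/NaHCO3 unmasks (3R)-3-hydroxyhex-5-ynal F4, which is used crude. The styryl group then enters as a nucleophile: the (E)-styrylzinc reagent made from phenylacetylene (Cp2Zr(H)Cl, then Me2Zn) adds to give (1E,5R)-1-phenyloct-1-en-7-yne-3,5-diol F5 as a mixture of C-3 epimers. MnO2 oxidises only the allylic hydroxyl, and the fallback comes back to the route at 10.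

Step 6. CO insertion and protonolysis on a polyfunctional substrate may give modest yields, and the enal is acid-sensitive. Fallback, setting out from 12: deprotonation (n-BuLi) and trapping with (CH2O)n gives (5R,7S,8E)-5,7-dimethoxy-9-phenylnon-8-en-2-yn-1-ol F6. NaAlH2(OCH2CH2OMe)2 reduces the propargylic alcohol trans-selectively to (2E,5R,7S,8E)-5,7-dimethoxy-9-phenylnona-2,8-dien-1-ol F7. MnO2 oxidises the allylic alcohol, and the fallback comes back to the route at 15.

Step 7. Catalyst-controlled addition to an elaborate enal carrying Lewis-basic ethers may give lower selectivity than model enals. Fallback, setting out from 15, builds the unsaturated lactone and hydrates it: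
- (+)-Ipc2B(allyl), made from (−)-α-pinene, adds to the Re face to give (4R,5E,8R,10S,11E)-8,10-dimethoxy-12-phenyldodeca-1,5,11-trien-4-ol F8.
- Acryloyl chloride/Et3N gives (4R,5E,8R,10S,11E)-8,10-dimethoxy-12-phenyldodeca-1,5,11-trien-4-yl prop-2-enoate F9.
- Ring-closing metathesis with RuCl2(PCy3)2(=CHPh), the first-generation Grubbs catalyst, gives (6R)-6-[(1E,4R,6S,7E)-4,6-dimethoxy-8-phenylocta-1,7-dien-1-yl]-5,6-dihydro-2H-pyran-2-one F10. The catalyst loads at the terminal allyl group and closes the six-membered lactone, as in goniothalamin syntheses.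
- CuCl/NaOtBu/DPEphos/B2pin2/MeOH adds boron to C-4 anti to the C-6 substituent to give (4S,6R)-6-[(1E,4R,6S,7E)-4,6-dimethoxy-8-phenylocta-1,7-dien-1-yl]-4-(4,4,5,5-tetramethyl-1,3,2-dioxaborolan-2-yl)oxan-2-one F11.
- NaBO3·4H2O oxidises F11 with retention, and the fallback comes back to the route at 21.

Further compounds
F1 | step 2 | 1,3-dithiane | C1CSCSC1
F2 | step 2 | 2-{[(2S)-oxiran-2-yl]methyl}-1,3-dithiane | O1C[C@@H]1CC2SCCCS2
F3 | step 2 | (2R)-1-(1,3-dithian-2-yl)pent-4-yn-2-ol | O[C@H](CC#C)CC1SCCCS1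
F4 | step 2 | (3R)-3-hydroxyhex-5-ynal | O[C@H](CC#C)CC=O
F5 | step 2 | (1E,5R)-1-phenyloct-1-en-7-yne-3,5-diol (mixture of C-3 epimers) | O[C@H](CC#C)CC(O)/C=C/c1ccccc1
F6 | step 6 | (5R,7S,8E)-5,7-dimethoxy-9-phenylnon-8-en-2-yn-1-ol | CO[C@H](CC#CCO)C[C@@H](/C=C/c1ccccc1)OC
F7 | step 6 | (2E,5R,7S,8E)-5,7-dimethoxy-9-phenylnona-2,8-dien-1-ol | CO[C@H](C/C=C/CO)C[C@@H](/C=C/c1ccccc1)OC
F8 | step 7 | (4R,5E,8R,10S,11E)-8,10-dimethoxy-12-phenyldodeca-1,5,11-trien-4-ol | CO[C@H](C/C=C/[C@H](O)CC=C)C[C@@H](/C=C/c1ccccc1)OC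
F9 | step 7 | (4R,5E,8R,10S,11E)-8,10-dimethoxy-12-phenyldodeca-1,5,11-trien-4-yl prop-2-enoate | CO[C@H](C/C=C/[C@H](OC(=O)C=C)CC=C)C[C@@H](/C=C/c1ccccc1)OC
F10 | step 7 | (6R)-6-[(1E,4R,6S,7E)-4,6-dimethoxy-8-phenylocta-1,7-dien-1-yl]-5,6-dihydro-2H-pyran-2-one | CO[C@H](C/C=C/[C@H]1CC=CC(=O)O1)C[C@@H](/C=C/c1ccccc1)OC
F11 | step 7 | (4S,6R)-6-[(1E,4R,6S,7E)-4,6-dimethoxy-8-phenylocta-1,7-dien-1-yl]-4-(4,4,5,5-tetramethyl-1,3,2-dioxaborolan-2-yl)oxan-2-one | CO[C@H](C/C=C/[C@H]1C[C@H](B2OC(C)(C)C(C)(C)O2)CC(=O)O1)C[C@@H](/C=C/c1ccccc1)OC
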